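The runs are calculated on assumed constants, noise included.

Take the fraction of L left, not the fraction made, and divide the logarithm of charged over remaining [L] by the time; this left-rate lets flasks of different size be set side by side.

| setting | red | green | ochre | violet |
|---|---|---|---|---|
| L | 80.0 mM | 48.0 mM | 80.0 mM | 32.0 mM |
| J | 96.0 mM | 64.0 mM | 96.0 mM | 38.0 mM |
| Q | 0.160 mM | 0.160 mM | 0.480 mM | 0.160 mM |
| time |  |  |  | 21 h |

- red run (time / h: [L] / mM): 2.6: 75.7; 5.2: 71.5; 7.9: 66.5; 10: 63.6; 13: 58.3; 16: 55.5; 18: 53.2; 21: 47.6
- green run (time / h: [L] / mM): 2.6: 44.7; 5.2: 42.5; 7.9: 40.9; 10: 37.8; 13: 34.1; 16: 31.5; 18: 29.5; 21: 27.6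
- ochre run (time / h: [L] / mM): 2.6: 60.5; 5.2: 46.2; 7.9: 33.0; 10: 25.2; 13: 18.1; 16: 9.9; 18: 7.3; 21: 4.3

(standard deviation of a reading: 1 mM)

- apparent order in [Q] of the starting rate, round the charge of the red run (the rate where two percent of its L have turned into E)
- the green run starts with 32.0 mM less of L and of J than the red run, and with no E. Compared where both hold the same amount of L, once fifteen percent of what the green run was charged with has turned into E, is the green run faster, slower or alike (within a tenth)?
- L in the violet run at 21 h, as a share of the L charged
- which of these the readings show (the second partner ties up the catalyst / a little impurity takes part of the catalyst at once / the second partner kills the catalyst / the loaded catalyst dies / nothing beyond the main steps / the product decays)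

- Overall: L + J -> E, with Q as catalyst.
- Constant volume, constant temperature.
- Bound and free are read together.
- "The second partner" is J.
- An order is taken over about fifteen percent of the charge, up and down.

The red run keeps 59.5% of its L at 21 h, and the ochre run keeps 57.8% at 5.2 h. These two flasks have the same L and J charges and stand at similar [L] here, so their left-rates compare the Q in them. A rate simply proportional to Q gives a ratio of 3.00, but these readings give 4.27. One pair of readings may mislead, since each carries a scatter of 1 mM. A second pair, the red run at 13 h and the ochre run at 2.6 h, gives 4.41, so the excess stands.

Suppose each flask loses the same amount of Q at once. The ratio is then ochre Q minus that amount over red Q minus that amount, which gives the lost catalyst, the Q gone before any turnover, as 0.0622 mM. The red run then works on 0.0978 mM. A catalyst dying slowly might imitate this, but the ochre left-rate is 0.150 h⁻¹ after 5.2 h, against 0.106 h⁻¹ before it, and the late flask shows no slowing. The order in Q round the red charge is the charge over its working part, 1.64.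

The violet run holds the red Q, and its L and J are the red charges scaled by about 0.400, so the first estimate is the red fraction left, 59.5%. The objection is that a smaller flask might lose its fraction faster. The green run, smaller than the red run, has a left-rate over 21 h just 1.07 times the red one, and its L to J ratio also differs, so the estimate stands.

The forecast gives 1.7 (1.4 to 2.1), alike, 54% (47% to 62%) and "a little impurity takes part of the catalyst at once", noting that “This ratio holds throughout the runs”. Its violet figure stands lower than the reckoning here.

The simulation gives 1.8, alike, 61.6% and "a little impurity takes part of the catalyst at once".

    Q + L → QL (1102 L mol⁻¹ h⁻¹)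
    QL + J → E + Q (280.4 L mol⁻¹ h⁻¹)
    Q + Lx → Jo

At the start, Lx took 0.0725 mM of Q into Jo at once; from then on, with L and J both present, Q took up L to form QL, and QL met J to give E and free Q again. The 0.0622 mM read from the runs put the order in Q round the red charge at 1.64, and the simulation gives 1.8. The violet run went through this cycle for 21 h on the 0.0875 mM of Q that Lx left it, and its left-rate divided by that Q came to 264 L mol⁻¹ h⁻¹.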